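The numbers in the tables stem from a simulated flask with made-up constants; the scatter is artificial.

I take c(dissolved substrate) to rise to one level while solid substrate is present, in Thursday's run and in the new flask alike, at the same temperature. This level is the invariant you carry from Thursday's run to the new flask.

| setting | Thursday's | flask |
|---|---|---|
| solid substrate | 0.020 M | 0.010 M |
| gas | 3.7 mM (held) | 3.7 mM (held) |
| remark | run made earlier |  |
| time |  | 50 min |

Thursday's run (percent of the solid substrate charged)

| time / min | target / % | dissolved substrate / % |
|---|---|---|
| 0.833 | 0 | 17 |
| 1.33 | 0 | 21 |
| 2.00 | 2 | 27 |
| 4.00 | 3 | 36 |
| 6.00 | 0 | 36 |
| 10.0 | 0 | 37 |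

(readings scatter by 1.5 percentage points)

- solid, in amounts per volume of the solution: solid substrate
- at the start none of partner is dissolved
- steps under discussion: solid substrate <-> dissolved substrate; partner -> side product; dissolved substrate + partner -> target; gas <-> partner
- at the start none of the solid substrate is in solution
- dissolved substrate means what is dissolved; the solid is not counted in it

- grey: doubling the solubility of the solid substrate, all else as stated
- red: doubling the dissolution coefficient of the solid substrate, all else as stated
- ochre: doubling the saturation concentration of gas, all else as stated
- blue: doubling the transfer coefficient of the gas, all else as stated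

- amount of target at 50 min, in percent of the solid substrate charged
- concentration of dissolved substrate in solution at 12 min, in percent of saturation
- the change that raises the amount of target at 50 min, in percent of the solid substrate charged most ("none" if none brings more than 2 percentage points) (grey / red / ochre / blue / none)
- amount of target at 50 min, in percent of the solid substrate charged, after blue

1. Thursday's dissolved substrate ends at a reading of 37 % of 0.020 M, so the level is 7.40 mM.

2. Its first reading gives a rate constant of 0.739 min⁻¹, a half-time of 0.939 min. This is far shorter than 12 min, so I expect the flask close to 100 % of saturation at that time.

3. Thursday's charge is twice the flask's. The level and the gas are the same in both, so I expect equal molar rates and, in the flask, twice Thursday's percentage at equal times.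

4. At that level the solution of the flask holds 74.0 % of its charge, which leaves the reserve 26.0 %, the target yield in percent of the charge at which I expect the solid to be used up. Thursday's reserve is 63.0 %.

5. Thursday's highest target reading is 3 % against a scatter of 1.5 percentage points, and that run has no reading of partner, so I give no number for the yield. I expect doubling the solubility to lift c(dissolved substrate) to the charge, 1.35 times the level, so I choose ochre, expecting it to double partner.

The forecast says 4 %, 99 %, ochre and 4.3 %, on the ground: “so the molar rate is the same, but the percentage doubles on half the charge”. Putting its yield back into my reserve, 4 % lies below 26.0 %, so on that yield solid substrate is still present.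

The flask gives 15.4 %, 99.5 %, ochre and 23.2 %. The forecast agrees on saturation and choice, and parts on both yields.

    solid substrate ⇌ dissolved substrate, rate k1*(cs1 - [dissolved substrate]) while solid is left; crystals form when [dissolved substrate] > cs1 (solubility = 7.50 mM, k = 0.0110 s⁻¹)
    partner → side product (k = 2.70 × 10⁻⁴ s⁻¹)
    dissolved substrate + partner → target (k = 0.0540 M⁻¹ s⁻¹)
    gas ⇌ partner, rate k4*(csat - [partner]) (kL = 5.90 × 10⁻⁴ s⁻¹)

At 50.0 min in the flask, dissolved substrate is made 0.997 times as fast as it is used, each step taken net, with 74.4 % dissolved, solid substrate at 10.2 %, and target at 15.4 %, less than the reserve. The same flask left until 2.0 h has target 42.6 %, above the reserve, solid 0 %, and dissolved substrate down at 57.4 %.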